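**Retrosynthetic overview**
1. Target 19 ⇐ 18 by loss of two silyl groups; the furan ring of the benzofuran is the last ring made.
2. 18 ⇐ 10 + 15: the benzofuran C2–C3 bond is cut. The formyl carbon of 10 reacts as an acyl anion (thiazolium carbene) with the CH2 of the o-quinone methide released from 15; acid then closes the furan ring.
3. 10 ⇐ 7 ⇐ 5: dehydrative C5-formylation of a δ-lactol obtained by linear hydroformylation; the dihydropyran ring is made first.
4. 5 ⇐ 4 ⇐ 2 + 3: one iridium-catalysed anti-(hydroxymethyl)allylation of silylated vanillin sets both stereocentres.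
5. 15 ⇐ 11: C-acetylation, differential silylation and benzylic bromination of methylhydroquinone.

Assumption: the (R) antipode of the ligand in step 2 is taken to give the (1R,2S)-diol 4; if the sense of induction is the opposite, the (S) antipode is used with no other change.

**Step 1**
Reactants: 1 vanillin (4-hydroxy-3-methoxybenzaldehyde)
Product: 2 3-methoxy-4-[(triisopropylsilyl)oxy]benzaldehyde
Conditions: i-Pr3SiCl (1.1 equiv), imidazole (2 equiv), DMF, 0 °C → rt
Reagents that add atoms: chlorotriisopropylsilane, CC(C)[Si](Cl)(C(C)C)C(C)C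
Why: Standard phenol silylation; the bulky aryl TIPS ether is chosen to survive mild base, the Vilsmeier step and one equivalent of fluoride later on.

**Step 2**
Reactants: 2 3-methoxy-4-[(triisopropylsilyl)oxy]benzaldehyde; 3 4-ethenyl-1,3-dioxolan-2-one (vinyl ethylene carbonate, racemic, 2 equiv)
Product: 4 (1R,2S)-2-ethenyl-1-{3-methoxy-4-[(triisopropylsilyl)oxy]phenyl}propane-1,3-diol
Conditions: [Ir(cod)Cl]2 (2.5 mol%), (R)-5,5′-bis(diphenylphosphino)-4,4′-bi-1,3-benzodioxole (5 mol%), 4-chloro-3-nitrobenzoic acid (10 mol%), Cs2CO3 (20 mol%), i-PrOH (2 equiv), THF, 90 °C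
Reagents that add atoms: none
Why: Iridium-catalysed transfer-hydrogenative carbonyl (hydroxymethyl)allylation; decarboxylative ionisation of 3 gives a (hydroxymethyl)allyl-iridium nucleophile that adds through a closed chair transition state from the (E)-σ-allyl form (anti relationship), while the chiral bisphosphine selects the aldehyde face, so both stereocentres (1R,2S) are set here.

**Step 3**
Reactants: 4 (1R,2S)-2-ethenyl-1-{3-methoxy-4-[(triisopropylsilyl)oxy]phenyl}propane-1,3-diol
Product: 5 (2S)-2-[(R)-hydroxy{3-methoxy-4-[(triisopropylsilyl)oxy]phenyl}methyl]but-3-en-1-yl acetate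
Conditions: AcCl (1.05 equiv), 2,4,6-collidine (2 equiv), CH2Cl2, −78 °C
Reagents that add atoms: acetyl chloride, CC(Cl)=O
Why: Kinetically selective O-acylation of the primary hydroxyl over the hindered secondary benzylic one; this acetate is the one kept in the target.

**Step 4**
Reactants: 5 (2S)-2-[(R)-hydroxy{3-methoxy-4-[(triisopropylsilyl)oxy]phenyl}methyl]but-3-en-1-yl acetate
Product: 7 [(2R,3S)-6-hydroxy-2-{3-methoxy-4-[(triisopropylsilyl)oxy]phenyl}oxan-3-yl]methyl acetate (anomeric mixture), via hydroxy aldehyde 6 (not isolated)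
Conditions: Rh(acac)(CO)2 (1 mol%), 4,5-bis(diphenylphosphino)-9,9-dimethylxanthene (2 mol%), CO/H2 (1:1, 10 bar), toluene, 70 °C
Reagents that add atoms: carbon monoxide, [C-]#[O+]
Why: Linear-selective rhodium hydroformylation of the terminal alkene (wide-bite-angle diphosphine); the aldehyde is trapped by the benzylic hydroxyl as the six-membered lactol, and the two stereocentres are not touched.

**Step 5**
Reactants: 7 [(2R,3S)-6-hydroxy-2-{3-methoxy-4-[(triisopropylsilyl)oxy]phenyl}oxan-3-yl]methyl acetate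
Product: 10 [(2R,3S)-5-formyl-2-{3-methoxy-4-[(triisopropylsilyl)oxy]phenyl}-3,4-dihydro-2H-pyran-3-yl]methyl acetate, via enol ether 8 (not isolated), via iminium chloride 9 (not isolated)
Conditions: POCl3 (3 equiv), DMF (6 equiv), pyridine (4 equiv), CH2Cl2, 0 → 40 °C; then ice-water
Reagents that add atoms: N,N-dimethylformamide, CN(C)C=O; water, O
Why: Vilsmeier–Haack (Arnold) formylation of a masked aldehyde; the chloroiminium salt activates the lactol hydroxyl, elimination gives enol ether 8, its nucleophilic β-carbon (C5) is formylated and hydrolysis of 9 gives the vinylogous formate, with the anomeric centre destroyed and C2/C3 unchanged.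

**Step 6**
Reactants: 11 methylhydroquinone (2-methylbenzene-1,4-diol)
Product: 12 1-(2,5-dihydroxy-4-methylphenyl)ethan-1-one
Conditions: AcOH (3 equiv), BF3·OEt2 (3 equiv), 100 °C; then H2O, 50 °C
Reagents that add atoms: acetic acid, CC(=O)O
Why: Friedel–Crafts (Fries-type) C-acetylation of the hydroquinone ortho to a hydroxyl and para to the methyl group, the most activated and least hindered position.

**Step 7**
Reactants: 12 1-(2,5-dihydroxy-4-methylphenyl)ethan-1-one
Product: 14 1-(5-{[tert-butyl(dimethyl)silyl]oxy}-4-methyl-2-[(triisopropylsilyl)oxy]phenyl)ethan-1-one, via mono-TBS ether 13 (not isolated)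
Conditions: t-BuMe2SiCl (1.05 equiv), imidazole (2 equiv), CH2Cl2, 0 °C; then i-Pr3SiOTf (1.2 equiv), 2,6-lutidine (1.5 equiv), 0 °C → rt
Reagents that add atoms: tert-butyl(chloro)dimethylsilane, CC(C)(C)[Si](C)(C)Cl; triisopropylsilyl trifluoromethanesulfonate, CC(C)[Si](OS(=O)(=O)C(F)(F)F)(C(C)C)C(C)C
Why: Chemoselective silylation; the free phenol reacts first with the silyl chloride, while the phenol hydrogen-bonded to the acetyl group needs the silyl triflate, which gives a labile TBS trigger next to the methyl group and a robust TIPS cap on the other oxygen.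

**Step 8**
Reactants: 14 1-(5-{[tert-butyl(dimethyl)silyl]oxy}-4-methyl-2-[(triisopropylsilyl)oxy]phenyl)ethan-1-one
Product: 15 1-[4-(bromomethyl)-5-{[tert-butyl(dimethyl)silyl]oxy}-2-[(triisopropylsilyl)oxy]phenyl]ethan-1-one
Conditions: N-bromosuccinimide (1.05 equiv), 2,2′-azobis(2-methylpropionitrile) (5 mol%), PhCF3, 80 °C
Reagents that add atoms: N-bromosuccinimide, O=C1CCC(=O)N1Br
Why: Wohl–Ziegler radical benzylic bromination; both free ring positions are flanked by two substituents, which disfavours ionic ring bromination.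

**Step 9**
Reactants: 10 [(2R,3S)-5-formyl-2-{3-methoxy-4-[(triisopropylsilyl)oxy]phenyl}-3,4-dihydro-2H-pyran-3-yl]methyl acetate; 15 1-[4-(bromomethyl)-5-{[tert-butyl(dimethyl)silyl]oxy}-2-[(triisopropylsilyl)oxy]phenyl]ethan-1-one (1.3 equiv)
Product: 18 [(2R,3S)-5-{6-acetyl-5-[(triisopropylsilyl)oxy]-1-benzofuran-2-yl}-2-{3-methoxy-4-[(triisopropylsilyl)oxy]phenyl}-3,4-dihydro-2H-pyran-3-yl]methyl acetate, via quinone methide 16 (not isolated), via hydroxy ketone 17 (not isolated)
Conditions: 3,4,5-trimethylthiazolium iodide (20 mol%), 1,8-diazabicyclo[5.4.0]undec-7-ene (20 mol%), CsF (1.1 equiv per 15), 18-crown-6 (10 mol%), CH2Cl2, −20 → 0 °C; then pyridinium p-toluenesulfonate (0.5 equiv), 4 Å molecular sieves, 35 °C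
Reagents that add atoms: none
Why: Proposed new method: the thiazol-2-ylidene adds to the formyl group of 10 to give a Breslow intermediate (acyl anion equivalent, favoured over β-reactivity because the β-carbon carries the ring oxygen) that attacks the exocyclic CH2 of o-quinone methide 16, which forms when fluoride cleaves only the unhindered aryl TBS ether of 15 and bromide leaves, and the o-hydroxybenzyl ketone 17 then cyclodehydrates under mild acid through a strongly stabilised oxocarbenium ion to the benzofuran; the closest known reaction type is the thiazolium-catalysed Stetter-type acylation of fluoride-generated o-quinone methides by simple aldehydes followed by acid cyclodehydration, and no stereocentre is formed or touched.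

**Step 10**
Reactants: 18 [(2R,3S)-5-{6-acetyl-5-[(triisopropylsilyl)oxy]-1-benzofuran-2-yl}-2-{3-methoxy-4-[(triisopropylsilyl)oxy]phenyl}-3,4-dihydro-2H-pyran-3-yl]methyl acetate
Product: 19 propolis-benzofuran A, [(2R,3S)-5-(6-acetyl-5-hydroxy-1-benzofuran-2-yl)-2-(4-hydroxy-3-methoxyphenyl)-3,4-dihydro-2H-pyran-3-yl]methyl acetate
Conditions: Bu4NF (2.5 equiv), AcOH (3 equiv), THF, 0 °C
Reagents that add atoms: none
Why: Buffered fluoride desilylation of the two aryl TIPS ethers; the acetic acid keeps the phenols protonated, so the primary acetate, the enol ether and the p-hydroxybenzylic C2–O bond (C2 configuration) are not disturbed.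

**Compound list**
1 | vanillin | COc1cc(C=O)ccc1O | starting material
2 | 3-methoxy-4-[(triisopropylsilyl)oxy]benzaldehyde | COc1cc(C=O)ccc1O[Si](C(C)C)(C(C)C)C(C)C | intermediate
3 | 4-ethenyl-1,3-dioxolan-2-one (racemic) | C=CC1COC(=O)O1 | starting material
4 | (1R,2S)-2-ethenyl-1-{3-methoxy-4-[(triisopropylsilyl)oxy]phenyl}propane-1,3-diol | COc1cc([C@H](O)[C@H](CO)C=C)ccc1O[Si](C(C)C)(C(C)C)C(C)C | intermediate
5 | (2S)-2-[(R)-hydroxy{3-methoxy-4-[(triisopropylsilyl)oxy]phenyl}methyl]but-3-en-1-yl acetate | COc1cc([C@H](O)[C@H](COC(C)=O)C=C)ccc1O[Si](C(C)C)(C(C)C)C(C)C | intermediate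
6 | (2S)-2-[(R)-hydroxy{3-methoxy-4-[(triisopropylsilyl)oxy]phenyl}methyl]-5-oxopentyl acetate | COc1cc([C@H](O)[C@H](COC(C)=O)CCC=O)ccc1O[Si](C(C)C)(C(C)C)C(C)C | intermediate
7 | [(2R,3S)-6-hydroxy-2-{3-methoxy-4-[(triisopropylsilyl)oxy]phenyl}oxan-3-yl]methyl acetate (anomeric mixture) | COc1cc([C@@H]2OC(O)CC[C@H]2COC(C)=O)ccc1O[Si](C(C)C)(C(C)C)C(C)C | intermediate
8 | [(2R,3S)-2-{3-methoxy-4-[(triisopropylsilyl)oxy]phenyl}-3,4-dihydro-2H-pyran-3-yl]methyl acetate | COc1cc([C@@H]2OC=CC[C@H]2COC(C)=O)ccc1O[Si](C(C)C)(C(C)C)C(C)C | intermediate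
9 | N-{[(2R,3S)-3-(acetoxymethyl)-2-{3-methoxy-4-[(triisopropylsilyl)oxy]phenyl}-3,4-dihydro-2H-pyran-5-yl]methylidene}-N-methylmethanaminium chloride | COc1cc([C@@H]2OC=C(C=[N+](C)C)C[C@H]2COC(C)=O)ccc1O[Si](C(C)C)(C(C)C)C(C)C.[Cl-] | intermediate
10 | [(2R,3S)-5-formyl-2-{3-methoxy-4-[(triisopropylsilyl)oxy]phenyl}-3,4-dihydro-2H-pyran-3-yl]methyl acetate | COc1cc([C@@H]2OC=C(C=O)C[C@H]2COC(C)=O)ccc1O[Si](C(C)C)(C(C)C)C(C)C | intermediate
11 | methylhydroquinone (2-methylbenzene-1,4-diol) | Cc1cc(O)ccc1O | starting material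
12 | 1-(2,5-dihydroxy-4-methylphenyl)ethan-1-one | CC(=O)c1cc(O)c(C)cc1O | intermediate
13 | 1-(5-{[tert-butyl(dimethyl)silyl]oxy}-2-hydroxy-4-methylphenyl)ethan-1-one | CC(=O)c1cc(O[Si](C)(C)C(C)(C)C)c(C)cc1O | intermediate
14 | 1-(5-{[tert-butyl(dimethyl)silyl]oxy}-4-methyl-2-[(triisopropylsilyl)oxy]phenyl)ethan-1-one | CC(=O)c1cc(O[Si](C)(C)C(C)(C)C)c(C)cc1O[Si](C(C)C)(C(C)C)C(C)C | intermediate
15 | 1-[4-(bromomethyl)-5-{[tert-butyl(dimethyl)silyl]oxy}-2-[(triisopropylsilyl)oxy]phenyl]ethan-1-one | CC(=O)c1cc(O[Si](C)(C)C(C)(C)C)c(CBr)cc1O[Si](C(C)C)(C(C)C)C(C)C | intermediate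
16 | 3-acetyl-6-methylidene-4-[(triisopropylsilyl)oxy]cyclohexa-2,4-dien-1-one | C=C1C=C(O[Si](C(C)C)(C(C)C)C(C)C)C(C(C)=O)=CC1=O | intermediate
17 | [(2R,3S)-5-{2-[4-acetyl-2-hydroxy-5-[(triisopropylsilyl)oxy]phenyl]acetyl}-2-{3-methoxy-4-[(triisopropylsilyl)oxy]phenyl}-3,4-dihydro-2H-pyran-3-yl]methyl acetate | COc1cc([C@@H]2OC=C(C(=O)Cc3cc(O[Si](C(C)C)(C(C)C)C(C)C)c(C(C)=O)cc3O)C[C@H]2COC(C)=O)ccc1O[Si](C(C)C)(C(C)C)C(C)C | intermediate
18 | [(2R,3S)-5-{6-acetyl-5-[(triisopropylsilyl)oxy]-1-benzofuran-2-yl}-2-{3-methoxy-4-[(triisopropylsilyl)oxy]phenyl}-3,4-dihydro-2H-pyran-3-yl]methyl acetate | COc1cc([C@@H]2OC=C(c3cc4cc(O[Si](C(C)C)(C(C)C)C(C)C)c(C(C)=O)cc4o3)C[C@H]2COC(C)=O)ccc1O[Si](C(C)C)(C(C)C)C(C)C | intermediate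
19 | propolis-benzofuran A | COc1cc([C@@H]2OC=C(c3cc4cc(O)c(C(C)=O)cc4o3)C[C@H]2COC(C)=O)ccc1O | target

**Step count**
Total: 10 steps. Longest linear sequence: 7 steps (steps 1–5, 9, 10); the aryl branch (steps 6–8) is 3 steps.

**Steps most likely to fail, with fallbacks**

Step 9 is the riskiest. The formyl group of 10 is a vinylogous formate and may form the Breslow intermediate slowly. The fluoride must also cleave the TBS ether of 15 while leaving three aryl TIPS ethers. If the TIPS cap para to the new phenol were lost, the quinone methide could tautomerise to an acetylquinone, which would oxidise the Breslow intermediate. The fallback gives up the carbene chemistry and builds the furan ring by alkyne coupling. It sets out from 10: dimethyl (1-diazo-2-oxopropyl)phosphonate with K2CO3 in MeOH gives the alkyne and also cleaves the acetate, giving [(2R,3S)-5-ethynyl-2-{3-methoxy-4-[(triisopropylsilyl)oxy]phenyl}-3,4-dihydro-2H-pyran-3-yl]methanol F1. Ac2O in pyridine restores the ester as the ethynyl acetate F2. Commercial 2-bromobenzene-1,4-diol with AcOH and BF3·OEt2 gives 1-(4-bromo-2,5-dihydroxyphenyl)ethan-1-one F3. Coupling of F2 and F3 with PdCl2(PPh3)2, CuI and Et3N in DMF at 70 °C gives the o-alkynylphenol F4 (not isolated), which closes 5-endo under the same conditions to the mono-silylated benzofuran F5. Bu4NF/AcOH then gives the target, so this fallback comes back to the route at 19.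

Step 5 may fail because the lactol has to lose water to the enol ether under the Vilsmeier conditions, and the acid-labile p-silyloxybenzylic ether is exposed to chloride and phosphorus acids. The fallback formylates the open-chain aldehyde tautomer under basic, non-ionising conditions. It sets out from 7: tert-butoxybis(dimethylamino)methane in toluene at 60 °C gives the enaminal (2S)-5-(dimethylamino)-4-formyl-2-[(R)-hydroxy{3-methoxy-4-[(triisopropylsilyl)oxy]phenyl}methyl]pent-4-en-1-yl acetate F6. Pyridinium p-toluenesulfonate in CH2Cl2 then lets the benzylic hydroxyl displace dimethylamine in a vinylogous transamidation-type ring closure, and the route is rejoined at 10.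

Step 8 may give ring bromination or α-bromination of the acetyl group on the electron-rich bis-silyl ether. The fallback brominates an electron-poor ester instead and carries the benzylic position as an acetate. It sets out from 12:
- Ac2O in pyridine gives 2-acetyl-5-methyl-1,4-phenylene diacetate F7.
- N-bromosuccinimide with 2,2′-azobis(2-methylpropionitrile) gives 2-acetyl-5-(bromomethyl)-1,4-phenylene diacetate F8.
- KOAc in DMF gives 2-acetyl-5-(acetoxymethyl)-1,4-phenylene diacetate F9.
- NH4OAc in aqueous MeOH removes only the two aryl acetates and gives (4-acetyl-2,5-dihydroxyphenyl)methyl acetate F10.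
- The one-flask silylation of step 7 passes through (4-acetyl-2-{[tert-butyl(dimethyl)silyl]oxy}-5-hydroxyphenyl)methyl acetate F11 (not isolated) and gives (4-acetyl-2-{[tert-butyl(dimethyl)silyl]oxy}-5-[(triisopropylsilyl)oxy]phenyl)methyl acetate F12.

Under the conditions of step 9, F12 loses the TBS group and then acetate to give the same quinone methide 16, which goes on through 17, so this fallback comes back to the route at 18.

**Further compounds**
F1 | step 9 | [(2R,3S)-5-ethynyl-2-{3-methoxy-4-[(triisopropylsilyl)oxy]phenyl}-3,4-dihydro-2H-pyran-3-yl]methanol | COc1cc([C@@H]2OC=C(C#C)C[C@H]2CO)ccc1O[Si](C(C)C)(C(C)C)C(C)C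
F2 | step 9 | [(2R,3S)-5-ethynyl-2-{3-methoxy-4-[(triisopropylsilyl)oxy]phenyl}-3,4-dihydro-2H-pyran-3-yl]methyl acetate | COc1cc([C@@H]2OC=C(C#C)C[C@H]2COC(C)=O)ccc1O[Si](C(C)C)(C(C)C)C(C)C
F3 | step 9 | 1-(4-bromo-2,5-dihydroxyphenyl)ethan-1-one | CC(=O)c1cc(O)c(Br)cc1O
F4 | step 9 | [(2R,3S)-5-[(4-acetyl-2,5-dihydroxyphenyl)ethynyl]-2-{3-methoxy-4-[(triisopropylsilyl)oxy]phenyl}-3,4-dihydro-2H-pyran-3-yl]methyl acetate | COc1cc([C@@H]2OC=C(C#Cc3cc(O)c(C(C)=O)cc3O)C[C@H]2COC(C)=O)ccc1O[Si](C(C)C)(C(C)C)C(C)C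
F5 | step 9 | [(2R,3S)-5-(6-acetyl-5-hydroxy-1-benzofuran-2-yl)-2-{3-methoxy-4-[(triisopropylsilyl)oxy]phenyl}-3,4-dihydro-2H-pyran-3-yl]methyl acetate | COc1cc([C@@H]2OC=C(c3cc4cc(O)c(C(C)=O)cc4o3)C[C@H]2COC(C)=O)ccc1O[Si](C(C)C)(C(C)C)C(C)C
F6 | step 5 | (2S)-5-(dimethylamino)-4-formyl-2-[(R)-hydroxy{3-methoxy-4-[(triisopropylsilyl)oxy]phenyl}methyl]pent-4-en-1-yl acetate | COc1cc([C@H](O)[C@H](COC(C)=O)CC(C=O)=CN(C)C)ccc1O[Si](C(C)C)(C(C)C)C(C)C
F7 | step 8 | 2-acetyl-5-methyl-1,4-phenylene diacetate | CC(=O)Oc1cc(C(C)=O)c(OC(C)=O)cc1C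
F8 | step 8 | 2-acetyl-5-(bromomethyl)-1,4-phenylene diacetate | CC(=O)Oc1cc(C(C)=O)c(OC(C)=O)cc1CBr
F9 | step 8 | 2-acetyl-5-(acetoxymethyl)-1,4-phenylene diacetate | CC(=O)OCc1cc(OC(C)=O)c(C(C)=O)cc1OC(C)=O
F10 | step 8 | (4-acetyl-2,5-dihydroxyphenyl)methyl acetate | CC(=O)OCc1cc(O)c(C(C)=O)cc1O
F11 | step 8 | (4-acetyl-2-{[tert-butyl(dimethyl)silyl]oxy}-5-hydroxyphenyl)methyl acetate | CC(=O)OCc1cc(O)c(C(C)=O)cc1O[Si](C)(C)C(C)(C)C
F12 | step 8 | (4-acetyl-2-{[tert-butyl(dimethyl)silyl]oxy}-5-[(triisopropylsilyl)oxy]phenyl)methyl acetate | CC(=O)OCc1cc(O[Si](C(C)C)(C(C)C)C(C)C)c(C(C)=O)cc1O[Si](C)(C)C(C)(C)C
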